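Numbering the carbocycle from the ketone C1 to the quaternary carbon C10 (C11–C13: lactone carbons), the route rests on disconnecting C7–C11. C7 is the only ring carbon lying between the oxygen-bearing carbons C6 and C8 and carries nothing but C11, so it stays a methylene until a rhodium carbenoid tethered to the C8 oxygen as a diazophosphonoacetate inserts into a C7–H bond. That single operation closes the five-membered lactone ring (C7, C8, O, C12, C11), sets C7 and leaves the phosphonate for methylenation. The precursor is the complete furanone-bridged ten-membered ring carrying the C6 epoxy ester, itself closed at C5–C6 by alkenylchromium addition to an aldehyde.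

Key step: step 20

Remark: C14 and C15 are the methyl groups on C10 and C4. Bridged macrocycles are named as 3,10-epoxycyclodeca-2,4-dien-1-ones with these locants, and several descriptors change with substitution although no centre is inverted.
Assumption: the ring closure of step 15 is taken to favour the alcohol with the C6 and C8 oxygens cis; the opposite outcome is covered by a fallback. In 31 the phosphonate is drawn trans to C6; either C11 epimer serves.

Step 1
Reactants: 1 2-methylprop-2-en-1-ol
Product: 2 (R)-2-methylglycidol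
Conditions: Ti(OiPr)4 (5 mol%), D-(−)-diisopropyl tartrate (6 mol%), cumene hydroperoxide, 4 Å sieves, CH2Cl2, −20 °C
Reagents that add atoms: cumene hydroperoxide, CC(C)(OO)c1ccccc1
Why: Sharpless asymmetric epoxidation, in which the titanium complex of the D-(−)-tartrate (the ester that gives (R)-glycidol from allyl alcohol) delivers oxygen to the same alkene face here and so sets the quaternary epoxide carbon as R.

Step 2
Reactants: 2 (R)-2-methylglycidol
Product: 3 (2S)-2-methyloxirane-2-carboxylic acid
Conditions: RuCl3 (2 mol%), NaIO4, CCl4/MeCN/H2O, 0 °C → rt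
Reagents that add atoms: water, O
Why: Sharpless ruthenium tetroxide oxidation (RuO4 formed from RuCl3 and NaIO4) takes the primary alcohol through the aldehyde hydrate to the acid without opening the epoxide, and the stereocentre is untouched, its descriptor changing from R to S only through the change in priorities.

Step 3
Reactants: 4 prop-2-yn-1-ol
Product: 6 (Z)-3-iodo-2-methylprop-2-en-1-ol, via alkenylmagnesium alkoxide 5 (not isolated)
Conditions: MeMgBr (2.5 equiv), CuI (10 mol%), THF, −10 °C → rt; then I2, −10 °C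
Reagents that add atoms: methylmagnesium bromide, C[Mg]Br; iodine, II
Why: Duboudin-type copper-catalysed carbomagnesiation, in which the magnesium alkoxide directs anti addition of methyl and magnesium across the alkyne so that magnesium ends on C3 cis to the CH2O group, and iodinolysis with retention gives the Z-iodide.

Step 4
Reactants: 6 (Z)-3-iodo-2-methylprop-2-en-1-ol
Product: 7 (Z)-3-iodo-2-methylprop-2-enal
Conditions: MnO2, CH2Cl2, rt, dark; used at once
Reagents that add atoms: none
Why: Allylic oxidation with MnO2 is neutral and heterogeneous, so the configurationally labile Z-iodoenal should form without isomerisation.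

Step 5
Reactants: 7 (Z)-3-iodo-2-methylprop-2-enal
Product: 8 (Z)-1-iodo-2-methylbut-1-en-3-yne
Conditions: Me3SiCHN2, LiN(iPr)2, THF, −78 °C; then 7, −78 °C → rt; H2O; kept as a THF solution
Reagents that add atoms: (trimethylsilyl)diazomethane, C[Si](C)(C)C=[N+]=[N-]
Why: Colvin rearrangement, in which the lithiated silyldiazomethane adds to the aldehyde, Peterson elimination and loss of N2 give an alkylidene carbene, and its 1,2-hydrogen shift gives the alkyne under non-nucleophilic conditions that leave the Z-iodoalkene alone.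

Step 6
Reactants: 9 (S)-lactic acid
Product: 10 (2S,5S)-2-tert-butyl-5-methyl-1,3-dioxolan-4-one
Conditions: t-BuCHO, p-TsOH (cat.), H2SO4 (cat.), pentane, reflux (Dean–Stark); crystallisation from pentane at −78 °C
Reagents that add atoms: pivalaldehyde, CC(C)(C)C=O
Why: Acid-catalysed acetalisation (Seebach's self-regeneration of stereocentres), in which the cis acetal is the thermodynamic product and is purified by crystallisation, so the lactic acid centre fixes the acetal carbon as 2S.

Step 7
Reactants: 10 (2S,5S)-2-tert-butyl-5-methyl-1,3-dioxolan-4-one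
Product: 12 (2S,5R)-2-tert-butyl-5-methyl-5-(prop-2-en-1-yl)-1,3-dioxolan-4-one, via lithium enolate 11 (not isolated)
Conditions: LiN(iPr)2, THF, −78 °C; then allyl bromide, −78 → −30 °C
Reagents that add atoms: allyl bromide, C=CCBr
Why: Alkylation of the planar lithium enolate occurs anti to the tert-butyl group, so allyl replaces the original hydrogen with overall retention and sets the quaternary carbon that becomes C10.

Step 8
Reactants: 12 (2S,5R)-2-tert-butyl-5-methyl-5-(prop-2-en-1-yl)-1,3-dioxolan-4-one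
Product: 14 (2S,5R)-2-tert-butyl-5-methyl-5-(2-oxoethyl)-1,3-dioxolan-4-one, via ozonide 13 (not isolated)
Conditions: O3, CH2Cl2, −78 °C; then PPh3, −78 °C → rt
Reagents that add atoms: ozone, [O-][O+]=O
Why: Ozonolysis with reductive work-up cleaves the only alkene to the aldehyde (the future C8) and leaves the acylal and the quaternary centre untouched.

Step 9
Reactants: 14 (2S,5R)-2-tert-butyl-5-methyl-5-(2-oxoethyl)-1,3-dioxolan-4-one
Product: 16 (2S,5R)-2-tert-butyl-5-[(2R)-2-hydroxypent-4-en-1-yl]-5-methyl-1,3-dioxolan-4-one, via borinate ester 15 (not isolated)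
Conditions: (+)-Ipc2B(CH2CH=CH2) [from (−)-α-pinene, salt-free], Et2O, −78 °C; then pH 7 buffer, 30% H2O2, MeOH, 0 °C
Reagents that add atoms: (+)-B-allyldiisopinocampheylborane, C=CCB([C@H]1C[C@H]2C[C@@H]([C@@H]1C)C2(C)C)[C@H]1C[C@H]2C[C@@H]([C@@H]1C)C2(C)C
Why: Brown allylboration through a chair-like six-membered transition state, in which this reagent (the one that gives (R)-1-phenylbut-3-en-1-ol from benzaldehyde) adds allyl to the Re face of the aldehyde and sets the carbinol carbon, the future C8, as R under reagent control.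

Step 10
Reactants: 16 (2S,5R)-2-tert-butyl-5-[(2R)-2-hydroxypent-4-en-1-yl]-5-methyl-1,3-dioxolan-4-one
Product: 17 (2S,5R)-2-tert-butyl-5-[(2R)-2-[(tert-butyldimethylsilyl)oxy]pent-4-en-1-yl]-5-methyl-1,3-dioxolan-4-one
Conditions: t-BuMe2SiOTf, 2,6-lutidine, CH2Cl2, −78 → 0 °C
Reagents that add atoms: tert-butyldimethylsilyl triflate, CC(C)(C)[Si](C)(C)OS(=O)(=O)C(F)(F)F
Why: Silylation with the triflate and a hindered base is fast at low temperature and caps the secondary alcohol before it can lactonise onto the acylal.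

Step 11
Reactants: 17 (2S,5R)-2-tert-butyl-5-[(2R)-2-[(tert-butyldimethylsilyl)oxy]pent-4-en-1-yl]-5-methyl-1,3-dioxolan-4-one
Product: 18 (2R,4R)-4-[(tert-butyldimethylsilyl)oxy]-2-hydroxy-N-methoxy-N,2-dimethylhept-6-enamide
Conditions: MeNH(OMe)·HCl, AlMe3, CH2Cl2, 0 °C → rt; aqueous work-up
Reagents that add atoms: N,O-dimethylhydroxylamine hydrochloride, CNOC.Cl
Why: Weinreb aminolysis with the aluminium amide opens the acylal at its carbonyl group, and the hemiacetal left on the tertiary oxygen loses pivalaldehyde on work-up, so the amide and the free tertiary alcohol appear together with both stereocentres untouched.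

Step 12
Reactants: 18 (2R,4R)-4-[(tert-butyldimethylsilyl)oxy]-2-hydroxy-N-methoxy-N,2-dimethylhept-6-enamide; 8 (Z)-1-iodo-2-methylbut-1-en-3-yne
Product: 20 (1Z,6R,8R)-8-[(tert-butyldimethylsilyl)oxy]-6-hydroxy-1-iodo-2,6-dimethylundeca-1,10-dien-3-yn-5-one, via lithium acetylide 19 (not isolated)
Conditions: LiN(SiMe3)2 (1.0 equiv on 18, 1.6 equiv on 8), THF, −78 °C; combine, −78 → 0 °C; AcOH
Reagents that add atoms: none
Why: Acylation of an alkynyllithium by a Weinreb amide stops at the chelated tetrahedral adduct so that the ynone appears only on quenching, while the silylamide base deprotonates the alkyne without iodine–lithium exchange and the tertiary alkoxide is carried as a spectator.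

Step 13
Reactants: 20 (1Z,6R,8R)-8-[(tert-butyldimethylsilyl)oxy]-6-hydroxy-1-iodo-2,6-dimethylundeca-1,10-dien-3-yn-5-one
Product: 21 (2R)-2-[(2R)-2-[(tert-butyldimethylsilyl)oxy]pent-4-en-1-yl]-5-[(1Z)-1-iodoprop-1-en-2-yl]-2-methylfuran-3(2H)-one
Conditions: (Ph3P)AuCl (5 mol%), AgOTf (5 mol%), toluene, rt
Reagents that add atoms: none
Why: Gold-catalysed 5-endo-dig cycloisomerisation of an α'-hydroxy ynone, in which the cationic monovalent gold complex activates the alkyne, the tertiary hydroxyl adds to C3 and protodeauration gives the 3(2H)-furanone with no stereocentre affected.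

Step 14
Reactants: 21 (2R)-2-[(2R)-2-[(tert-butyldimethylsilyl)oxy]pent-4-en-1-yl]-5-[(1Z)-1-iodoprop-1-en-2-yl]-2-methylfuran-3(2H)-one
Product: 23 (3S)-3-[(tert-butyldimethylsilyl)oxy]-4-[(2R)-5-[(1Z)-1-iodoprop-1-en-2-yl]-2-methyl-3-oxo-2,3-dihydrofuran-2-yl]butanal, via diol 22 (not isolated)
Conditions: OsO4 (2 mol%), NaIO4, 2,6-lutidine, dioxane/H2O 3:1, rt
Reagents that add atoms: sodium periodate (oxygen delivered through OsO4), [Na+].[O-]I(=O)(=O)=O
Why: Lemieux–Johnson oxidation, in which OsO4 should dihydroxylate the monosubstituted terminal alkene well before the electron-poor trisubstituted iodoalkene or the vinylogous ester double bond, and periodate cleaves the diol to the C6 aldehyde.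

Step 15
Reactants: 23 (3S)-3-[(tert-butyldimethylsilyl)oxy]-4-[(2R)-5-[(1Z)-1-iodoprop-1-en-2-yl]-2-methyl-3-oxo-2,3-dihydrofuran-2-yl]butanal
Product: 24 (4Z,6S,8R,10R)-8-[(tert-butyldimethylsilyl)oxy]-6-hydroxy-4,10-dimethyl-3,10-epoxycyclodeca-2,4-dien-1-one
Conditions: CrCl2 (8 equiv), NiCl2 (0.1 equiv), DMSO, rt, 2 mM, slow addition
Reagents that add atoms: none
Why: Nozaki–Hiyama–Kishi reaction, in which nickel-catalysed formation of the alkenylchromium species from the Z-iodide with retention and its addition to the aldehyde at high dilution close the C5–C6 bond, and C6 is set by substrate control, the aldehyde being expected to add through the ring conformer that places the new oxygen on the face of the C8 silyl ether.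

Step 16
Reactants: 24 (4Z,6S,8R,10R)-8-[(tert-butyldimethylsilyl)oxy]-6-hydroxy-4,10-dimethyl-3,10-epoxycyclodeca-2,4-dien-1-one; 3 (2S)-2-methyloxirane-2-carboxylic acid
Product: 26 (4Z,6S,8R,10R)-8-[(tert-butyldimethylsilyl)oxy]-4,10-dimethyl-1-oxo-3,10-epoxycyclodeca-2,4-dien-6-yl (2S)-2-methyloxirane-2-carboxylate, via mixed anhydride 25 (not isolated)
Conditions: 3, 2,4,6-trichlorobenzoyl chloride, Et3N, THF, rt; then 24, DMAP, toluene, rt
Reagents that add atoms: none
Why: Yamaguchi esterification through the mixed anhydride acylates the hindered allylic alcohol with retention at C6 and without opening the epoxide.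

Step 17
Reactants: 26 (4Z,6S,8R,10R)-8-[(tert-butyldimethylsilyl)oxy]-4,10-dimethyl-1-oxo-3,10-epoxycyclodeca-2,4-dien-6-yl (2S)-2-methyloxirane-2-carboxylate
Product: 27 (4Z,6S,8R,10R)-8-hydroxy-4,10-dimethyl-1-oxo-3,10-epoxycyclodeca-2,4-dien-6-yl (2S)-2-methyloxirane-2-carboxylate
Conditions: HF·pyridine, pyridine, THF, 0 °C → rt
Reagents that add atoms: none
Why: Buffered HF·pyridine cleaves the secondary silyl ether under mildly acidic conditions that should neither open the electron-poor epoxide nor move the acyl group from O6 to O8.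

Step 18
Reactants: 27 (4Z,6S,8R,10R)-8-hydroxy-4,10-dimethyl-1-oxo-3,10-epoxycyclodeca-2,4-dien-6-yl (2S)-2-methyloxirane-2-carboxylate; 28 (diethoxyphosphoryl)acetic acid
Product: 29 (4Z,6S,8R,10R)-8-{[(diethoxyphosphoryl)acetyl]oxy}-4,10-dimethyl-1-oxo-3,10-epoxycyclodeca-2,4-dien-6-yl (2S)-2-methyloxirane-2-carboxylate
Conditions: dicyclohexylcarbodiimide, DMAP (cat.), CH2Cl2, 0 °C → rt
Reagents that add atoms: none
Why: Steglich esterification of the unhindered secondary C8 alcohol with the phosphonoacetic acid under near-neutral conditions.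

Step 19
Reactants: 29 (4Z,6S,8R,10R)-8-{[(diethoxyphosphoryl)acetyl]oxy}-4,10-dimethyl-1-oxo-3,10-epoxycyclodeca-2,4-dien-6-yl (2S)-2-methyloxirane-2-carboxylate
Product: 30 (4Z,6S,8R,10R)-8-{[diazo(diethoxyphosphoryl)acetyl]oxy}-4,10-dimethyl-1-oxo-3,10-epoxycyclodeca-2,4-dien-6-yl (2S)-2-methyloxirane-2-carboxylate
Conditions: 4-acetamidobenzenesulfonyl azide, DBU, MeCN, 0 °C → rt
Reagents that add atoms: 4-acetamidobenzenesulfonyl azide, CC(=O)Nc1ccc(cc1)S(=O)(=O)N=[N+]=[N-]
Why: Regitz diazo transfer, in which the DBU-generated phosphonoacetate anion attacks the sulfonyl azide and expels the sulfonamide, a reaction open only to the doubly activated methylene.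

Step 20
Reactants: 30 (4Z,6S,8R,10R)-8-{[diazo(diethoxyphosphoryl)acetyl]oxy}-4,10-dimethyl-1-oxo-3,10-epoxycyclodeca-2,4-dien-6-yl (2S)-2-methyloxirane-2-carboxylate
Product: 31 (6R,7R,8S,10R,11R)-11-(diethoxyphosphoryl) trans-fused 8,12-lactone carrying the C6 (2S)-2-methyloxirane-2-carboxylate
Conditions: Rh2(OAc)4 (5 mol%), ClCH2CH2Cl, 80 °C, 30 added over 6 h, 2 mM
Reagents that add atoms: none
Why: Rh2(OAc)4 decomposes the diazo ester with loss of N2 to an electrophilic rhodium carbenoid, which inserts into a C7–H bond through a concerted three-centre transition state with retention at C7. The closest known reaction type is the dirhodium tetracarboxylate-catalysed 1,5 C–H insertion of α-diazo-α-(dialkoxyphosphoryl)acetates of secondary alcohols to α-phosphono-γ-butyrolactones. The lactone ring (C7, C8, O, C12, C11) closes by formation of C11–C7 in the five-membered 1,5-insertion mode that ester-tethered carbenoids favour. C7 is set by which diastereotopic hydrogen the carbenoid reaches: with C6 and C9 antiperiplanar about C7–C8, as expected for the ten-membered ring, the hydrogen gauche to O8 is the one whose replacement gives the trans fusion, while C11 forms or equilibrates with the phosphonate trans to C6 and is erased in step 21. The step needs selectivity against C9–H (neopentyl, next to quaternary C10 and β to the furanone oxygen), C6–H (six-membered closure, deactivated by the acyloxy group installed beforehand), C8–H (β-lactone), the C4=C5 alkene and the epoxide oxygen, all of which demand larger or more strained transition states. The phosphonate tempers the carbenoid, and slow addition at high dilution suppresses bimolecular pathways.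

Step 21
Reactants: 31 (6R,7R,8S,10R,11R)-11-(diethoxyphosphoryl) trans-fused 8,12-lactone carrying the C6 (2S)-2-methyloxirane-2-carboxylate
Product: 32 CNP0321429.1, the (4Z,6R,7R,8S,10R) α-methylene 8,12-lactone with the C6 (2S)-2-methyloxirane-2-carboxylate
Conditions: K2CO3, 37% aq. HCHO, THF, 0 °C → rt
Reagents that add atoms: formaldehyde, C=O
Why: Horner–Wadsworth–Emmons olefination, in which the phosphonate-stabilised lactone anion adds to formaldehyde and expels diethyl phosphate to give the exocyclic methylene, removing the C11 centre under conditions too mild to epimerise C7 or cleave the esters.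

Compound list
1 | 2-methylprop-2-en-1-ol | CC(=C)CO | starting material
2 | (R)-2-methylglycidol, [(2R)-2-methyloxiran-2-yl]methanol | OC[C@]1(C)CO1 | intermediate
3 | (2S)-2-methyloxirane-2-carboxylic acid | OC(=O)[C@]1(C)CO1 | intermediate
4 | prop-2-yn-1-ol | OCC#C | starting material
5 | bromomagnesium (Z)-3-(bromomagnesio)-2-methylprop-2-en-1-olate (alkenylmagnesium alkoxide, not isolated) | Br[Mg]OC/C(C)=C\[Mg]Br | intermediate
6 | (Z)-3-iodo-2-methylprop-2-en-1-ol | OC/C(C)=C\I | intermediate
7 | (Z)-3-iodo-2-methylprop-2-enal | O=C/C(C)=C\I | intermediate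
8 | (Z)-1-iodo-2-methylbut-1-en-3-yne | C#C/C(C)=C\I | intermediate
9 | (S)-lactic acid | C[C@H](O)C(O)=O | starting material
10 | (2S,5S)-2-tert-butyl-5-methyl-1,3-dioxolan-4-one | C[C@@H]1O[C@H](C(C)(C)C)OC1=O | intermediate
11 | lithium (2S)-2-tert-butyl-5-methyl-1,3-dioxol-4-olate (lithium enolate, not isolated) | CC1=C(O[Li])O[C@@H](C(C)(C)C)O1 | intermediate
12 | (2S,5R)-2-tert-butyl-5-methyl-5-(prop-2-en-1-yl)-1,3-dioxolan-4-one | C[C@]1(CC=C)O[C@H](C(C)(C)C)OC1=O | intermediate
13 | ozonide of 12, (2S,5R)-2-tert-butyl-5-methyl-5-(1,2,4-trioxolan-3-ylmethyl)-1,3-dioxolan-4-one, epimers at the trioxolane carbon (not isolated) | C[C@]1(CC2OCOO2)O[C@H](C(C)(C)C)OC1=O | intermediate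
14 | (2S,5R)-2-tert-butyl-5-methyl-5-(2-oxoethyl)-1,3-dioxolan-4-one | C[C@]1(CC=O)O[C@H](C(C)(C)C)OC1=O | intermediate
15 | diisopinocampheylborinate ester of 16 (not isolated) | C[C@]1(C[C@H](OB([C@H]2C[C@H]3C[C@@H]([C@@H]2C)C3(C)C)[C@H]2C[C@H]3C[C@@H]([C@@H]2C)C3(C)C)CC=C)O[C@H](C(C)(C)C)OC1=O | intermediate
16 | (2S,5R)-2-tert-butyl-5-[(2R)-2-hydroxypent-4-en-1-yl]-5-methyl-1,3-dioxolan-4-one | C[C@]1(C[C@H](O)CC=C)O[C@H](C(C)(C)C)OC1=O | intermediate
17 | (2S,5R)-2-tert-butyl-5-[(2R)-2-[(tert-butyldimethylsilyl)oxy]pent-4-en-1-yl]-5-methyl-1,3-dioxolan-4-one | C[C@]1(C[C@H](O[Si](C)(C)C(C)(C)C)CC=C)O[C@H](C(C)(C)C)OC1=O | intermediate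
18 | (2R,4R)-4-[(tert-butyldimethylsilyl)oxy]-2-hydroxy-N-methoxy-N,2-dimethylhept-6-enamide | CON(C)C(=O)[C@](C)(O)C[C@H](O[Si](C)(C)C(C)(C)C)CC=C | intermediate
19 | [(Z)-4-iodo-3-methylbut-3-en-1-yn-1-yl]lithium (lithium acetylide of 8, not isolated) | [Li]C#C/C(C)=C\I | intermediate
20 | (1Z,6R,8R)-8-[(tert-butyldimethylsilyl)oxy]-6-hydroxy-1-iodo-2,6-dimethylundeca-1,10-dien-3-yn-5-one | I/C=C(C)\C#CC(=O)[C@](C)(O)C[C@H](O[Si](C)(C)C(C)(C)C)CC=C | intermediate
21 | (2R)-2-[(2R)-2-[(tert-butyldimethylsilyl)oxy]pent-4-en-1-yl]-5-[(1Z)-1-iodoprop-1-en-2-yl]-2-methylfuran-3(2H)-one | I/C=C(C)\C1=CC(=O)[C@@](C)(C[C@H](O[Si](C)(C)C(C)(C)C)CC=C)O1 | intermediate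
22 | 4,5-diol from dihydroxylation of the terminal alkene of 21, epimers at the new carbinol (not isolated) | I/C=C(C)\C1=CC(=O)[C@@](C)(C[C@H](O[Si](C)(C)C(C)(C)C)CC(O)CO)O1 | intermediate
23 | (3S)-3-[(tert-butyldimethylsilyl)oxy]-4-[(2R)-5-[(1Z)-1-iodoprop-1-en-2-yl]-2-methyl-3-oxo-2,3-dihydrofuran-2-yl]butanal | I/C=C(C)\C1=CC(=O)[C@@](C)(C[C@H](O[Si](C)(C)C(C)(C)C)CC=O)O1 | intermediate
24 | (4Z,6S,8R,10R)-8-[(tert-butyldimethylsilyl)oxy]-6-hydroxy-4,10-dimethyl-3,10-epoxycyclodeca-2,4-dien-1-one | CC(C)(C)[Si](C)(C)O[C@H]1C[C@@]2(C)OC(=CC2=O)/C(C)=C\[C@@H](O)C1 | intermediate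
25 | (2S)-2-methyloxirane-2-carboxylic 2,4,6-trichlorobenzoic anhydride (not isolated) | O=C(OC(=O)[C@]1(C)CO1)c1c(Cl)cc(Cl)cc1Cl | intermediate
26 | (4Z,6S,8R,10R)-8-[(tert-butyldimethylsilyl)oxy]-4,10-dimethyl-1-oxo-3,10-epoxycyclodeca-2,4-dien-6-yl (2S)-2-methyloxirane-2-carboxylate | CC(C)(C)[Si](C)(C)O[C@H]1C[C@@]2(C)OC(=CC2=O)/C(C)=C\[C@@H](OC(=O)[C@]3(C)CO3)C1 | intermediate
27 | (4Z,6S,8R,10R)-8-hydroxy-4,10-dimethyl-1-oxo-3,10-epoxycyclodeca-2,4-dien-6-yl (2S)-2-methyloxirane-2-carboxylate | O[C@H]1C[C@@]2(C)OC(=CC2=O)/C(C)=C\[C@@H](OC(=O)[C@]3(C)CO3)C1 | intermediate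
28 | (diethoxyphosphoryl)acetic acid | OC(=O)CP(=O)(OCC)OCC | starting material
29 | (4Z,6S,8R,10R)-8-{[(diethoxyphosphoryl)acetyl]oxy}-4,10-dimethyl-1-oxo-3,10-epoxycyclodeca-2,4-dien-6-yl (2S)-2-methyloxirane-2-carboxylate | CCOP(=O)(OCC)CC(=O)O[C@H]1C[C@@]2(C)OC(=CC2=O)/C(C)=C\[C@@H](OC(=O)[C@]3(C)CO3)C1 | intermediate
30 | (4Z,6S,8R,10R)-8-{[diazo(diethoxyphosphoryl)acetyl]oxy}-4,10-dimethyl-1-oxo-3,10-epoxycyclodeca-2,4-dien-6-yl (2S)-2-methyloxirane-2-carboxylate | [N-]=[N+]=C(P(=O)(OCC)OCC)C(=O)O[C@H]1C[C@@]2(C)OC(=CC2=O)/C(C)=C\[C@@H](OC(=O)[C@]3(C)CO3)C1 | intermediate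
31 | (6R,7R,8S,10R,11R)-11-(diethoxyphosphoryl) trans-fused 8,12-lactone of the furanone-bridged ring, C6 (2S)-2-methyloxirane-2-carboxylate | CCOP(=O)(OCC)[C@H]1C(=O)O[C@H]2C[C@@]3(C)OC(=CC3=O)/C(C)=C\[C@@H](OC(=O)[C@]4(C)CO4)[C@H]12 | intermediate
32 | CNP0321429.1, (4Z,6R,7R,8S,10R) α-methylene 8,12-lactone, C6 (2S)-2-methyloxirane-2-carboxylate | C=C1C(=O)O[C@H]2C[C@@]3(C)OC(=CC3=O)/C(C)=C\[C@@H](OC(=O)[C@]3(C)CO3)[C@H]12 | target

Total step count: 21. Longest linear sequence: 16 steps (steps 6–21, from (S)-lactic acid 9 to 32).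

Steps most likely to fail

Step 20. The carbenoid may insert at the wrong site (C9–H, or C8–H to a β-lactone), add to the C4=C5 alkene, be trapped by the epoxide oxygen, or reach the other C7 hydrogen and close a cis-fused lactone. Fallback, setting out from 24 and coming back to the route at 32: C7–C11 is made by enolate alkylation instead of C–H insertion. Dess–Martin oxidation of 24 gives the C6 ketone, dienone F1. Its kinetic lithium enolate (LiN(SiMe3)2, THF, −78 °C; only C7 carries α-hydrogens) is alkylated with methyl iodoacetate anti to the C8 silyl ether to give the keto ester F2. HF·pyridine removes the silyl group and the freed C8 hydroxyl closes onto the methyl ester to give the trans-fused keto lactone F3. Luche reduction (NaBH4, CeCl3, MeOH, −78 °C) gives the hydroxy lactone F4; should the C6 epimer form, it would be inverted during esterification by the Mitsunobu procedure of the next fallback. Yamaguchi esterification with 3 (through 25) gives the lactone ester F5, which lacks only C13. Its lithium enolate is trapped with dimethylmethyleneiminium iodide to give the Mannich base F6. Methylation with MeI gives the ammonium iodide F7, and NaHCO3 then eliminates trimethylamine to give 32.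

Step 15. The ring-closing addition may show poor facial selectivity at C6, and intermolecular coupling may compete with cyclisation. Fallback, setting out from 23 and coming back at 26: the alcohol epimeric at C6, 6-epi alcohol F8, is not discarded. Mitsunobu esterification of F8 with acid 3 (PPh3, diisopropyl azodicarboxylate, toluene, 0 °C) displaces the activated hydroxyl with inversion and gives ester 26 directly. Both epimers therefore converge, the cis alcohol by acylation with retention and the trans alcohol by SN2 esterification.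

Step 14. Oxidation may not stop at the terminal alkene, with competing dihydroxylation of the furanone C2=C3 bond or the iodoalkene. Fallback, setting out from 17 and coming back at 23: the alkene is cleaved while it is the only C=C bond in the molecule. Ozonolysis of 17 (O3, CH2Cl2, −78 °C; Me2S) gives the silyloxy aldehyde F9, which is protected at once (CH(OMe)3, pyridinium p-toluenesulfonate, MeOH) as the dimethyl acetal F10. The conditions of steps 11 to 13 then give the Weinreb amide acetal F11, the hydroxy ynone acetal F12 and the furanone acetal F13. Mild hydrolysis (LiBF4, wet MeCN) releases aldehyde 23.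

Further compounds
F1 | step 20 | (4Z,8S,10R)-8-[(tert-butyldimethylsilyl)oxy]-4,10-dimethyl-3,10-epoxycyclodeca-2,4-diene-1,6-dione (dienone) | CC(C)(C)[Si](C)(C)O[C@H]1C[C@@]2(C)OC(=CC2=O)/C(C)=C\C(=O)C1
F2 | step 20 | methyl ester of the C7-carboxymethyl derivative of F1 (keto ester, C7 substituent trans to the C8 silyl ether) | CC(C)(C)[Si](C)(C)O[C@H]1C[C@@]2(C)OC(=CC2=O)/C(C)=C\C(=O)[C@@H]1CC(=O)OC
F3 | step 20 | trans-fused 8,12-lactone with C6 ketone (keto lactone) | C1C(=O)O[C@H]2C[C@@]3(C)OC(=CC3=O)/C(C)=C\C(=O)[C@H]12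
F4 | step 20 | trans-fused 8,12-lactone with free C6 hydroxyl (hydroxy lactone) | C1C(=O)O[C@H]2C[C@@]3(C)OC(=CC3=O)/C(C)=C\[C@@H](O)[C@H]12
F5 | step 20 | 13-nor analogue of 32 (lactone ester lacking the methylene) | C1C(=O)O[C@H]2C[C@@]3(C)OC(=CC3=O)/C(C)=C\[C@@H](OC(=O)[C@]4(C)CO4)[C@H]12
F6 | step 20 | 11-(dimethylaminomethyl) lactone, C11 epimers (Mannich base) | CN(C)CC1C(=O)O[C@H]2C[C@@]3(C)OC(=CC3=O)/C(C)=C\[C@@H](OC(=O)[C@]4(C)CO4)[C@H]12
F7 | step 20 | 11-(trimethylammoniomethyl) lactone iodide (ammonium iodide) | C[N+](C)(C)CC1C(=O)O[C@H]2C[C@@]3(C)OC(=CC3=O)/C(C)=C\[C@@H](OC(=O)[C@]4(C)CO4)[C@H]12.[I-]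
F8 | step 15 | (4Z,6R,8R,10R)-8-[(tert-butyldimethylsilyl)oxy]-6-hydroxy-4,10-dimethyl-3,10-epoxycyclodeca-2,4-dien-1-one (6-epi alcohol) | CC(C)(C)[Si](C)(C)O[C@H]1C[C@@]2(C)OC(=CC2=O)/C(C)=C\[C@H](O)C1
F9 | step 14 | silyloxy aldehyde from ozonolysis of 17 | C[C@]1(C[C@H](O[Si](C)(C)C(C)(C)C)CC=O)O[C@H](C(C)(C)C)OC1=O
F10 | step 14 | dimethyl acetal of F9 | C[C@]1(C[C@H](O[Si](C)(C)C(C)(C)C)CC(OC)OC)O[C@H](C(C)(C)C)OC1=O
F11 | step 14 | Weinreb amide acetal (analogue of 18) | CON(C)C(=O)[C@](C)(O)C[C@H](O[Si](C)(C)C(C)(C)C)CC(OC)OC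
F12 | step 14 | hydroxy ynone acetal (analogue of 20) | I/C=C(C)\C#CC(=O)[C@](C)(O)C[C@H](O[Si](C)(C)C(C)(C)C)CC(OC)OC
F13 | step 14 | furanone acetal (dimethyl acetal of 23) | I/C=C(C)\C1=CC(=O)[C@@](C)(C[C@H](O[Si](C)(C)C(C)(C)C)CC(OC)OC)O1
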